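A direct plan would close the pyranone first, going from 2'-hydroxy-4',5',6'-trimethoxyacetophenone A1 to the chromone-2-carbaldehyde A2, and would then build ring B on that carbon: olefination to the α-methoxy enone A3, malonate Michael–Dieckmann annulation and decarboxylation to the 4-methoxycyclohexane-1,3-dione A4, dehydrogenation to the resorcinol flavone A5, and cleavage of the C5 methyl ether.
Its weakest steps would be:
- the annulation, where the malonate would have to choose among three electrophilic carbons, and three stereocentres would be made only to be erased;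
- the aromatisation of A4 over Pd/C at 150 °C, where loss of methanol aromatises the ring as well as loss of hydrogen does and would delete the 2'-methoxy group on late material;
- the last-step BCl3 demethylation on the free resorcinol, whose 3'-O–B bond would bring boron next to the 2'-methoxy group as well as to C5.

**Plan of the new route**
The new route would cut ring A instead. C8–H goes back to a C8–O triflate of a 5,8-hydroquinone, then C4a–C5 is cut (6π electrocyclisation of a dienylketene) and C8–C8a (addition of a C6-lithiated 2-aryl-4-pyranone to dimethyl squarate). The pyranone is cut at C2–C3 and O1–C8a. Rings arise in the order B (bought), C, A.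
The feature that allows this: C5(OH)–C6(OMe)–C7(OMe)–C8 of ring A are the four carbons of dimethyl squarate with both methoxy groups in place, and C4a=C8a is the enol-ether C=C of a 4-pyranone. The C5 hydroxyl is peri to the C4 carbonyl, so chelation tells it from the surplus oxygen at C8.
Ring B is bought aromatic and its 2'-methoxy group is set on the arene (no annulation, no dehydrogenation). The 5-hydroxyl is born free from a squarate carbonyl (no Lewis-acid ether cleavage).

Key step: step 6

Remark: 1, 4 and 8 are taken as commercial; the lithiation in step 5 is drawn at C6 of the pyranone, the carbon α to the ring oxygen.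

**Step 1**
Reactants: 1 3,5-bis(benzyloxy)benzoic acid
Product: 2 3,5-bis(benzyloxy)-2-bromobenzoic acid
Conditions: NBS (1.05 equiv), MeCN, 0 °C to rt
Reagents that add atoms: N-bromosuccinimide, O=C1CCC(=O)N1Br
Why: Electrophilic aromatic bromination, in which C2 (ortho to one benzyloxy group, para to the other) is attacked in preference to C4 (wedged between both ether groups), is the usual outcome for 3,5-dialkoxybenzoic acids, and the stoichiometric amount of NBS should hold back 2,6-dibromination.

**Step 2**
Reactants: 2 3,5-bis(benzyloxy)-2-bromobenzoic acid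
Product: 3 3,5-bis(benzyloxy)-2-methoxybenzoic acid
Conditions: NaOMe (6 equiv), CuBr (0.2 equiv), EtOAc (0.4 equiv), MeOH, 110 °C (sealed); then 1 M HCl
Reagents that add atoms: sodium methoxide, [Na+].[O-]C
Why: Ullmann-type copper-catalysed methoxylation of an aryl bromide, here helped by the ortho carboxylate that holds the monovalent copper next to the C–Br bond (as in the classical substitutions of 2-bromobenzoic acids), should replace bromide by methoxide while the benzyl ethers are inert to methoxide, and any hydrodebrominated material is simply 1.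

**Step 3**
Reactants: 3 3,5-bis(benzyloxy)-2-methoxybenzoic acid; 4 (E)-4-methoxybut-3-en-2-one
Product: 6 (E)-1-[3,5-bis(benzyloxy)-2-methoxyphenyl]-5-methoxypent-4-ene-1,3-dione, via acid chloride 5 (not isolated)
Conditions: (COCl)2 (1.5 equiv), DMF (cat.), CH2Cl2, 0 °C to rt, evaporate; 4 (2.2 equiv), LiN(SiMe3)2 (2.2 equiv), THF, −78 °C, then 5, −78 °C; 1 M HCl
Reagents that add atoms: none
Why: Crossed Claisen-type C-acylation of the kinetic (methyl-side) lithium enolate of 4 by the acid chloride 5 is the known entry to β-methoxyvinyl 1,3-diketones, and the second equivalent of enolate deprotonates the more acidic product and so prevents a second acylation.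

**Step 4**
Reactants: 6 (E)-1-[3,5-bis(benzyloxy)-2-methoxyphenyl]-5-methoxypent-4-ene-1,3-dione
Product: 7 2-[3,5-bis(benzyloxy)-2-methoxyphenyl]-4H-pyran-4-one
Conditions: TFA (2 equiv), CH2Cl2, rt
Reagents that add atoms: none
Why: Acid-catalysed cyclisation by conjugate addition–elimination, in which the enol oxygen of the aryl ketone adds 6-endo to the β-methoxy enone terminus and methanol is lost, is the established closure of such diketones to 2-substituted 4-pyranones, and benzyl aryl ethers tolerate a short exposure to TFA at room temperature.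

**Step 5**
Reactants: 7 2-[3,5-bis(benzyloxy)-2-methoxyphenyl]-4H-pyran-4-one; 8 dimethyl squarate (3,4-dimethoxycyclobut-3-ene-1,2-dione)
Product: 10 4-{6-[3,5-bis(benzyloxy)-2-methoxyphenyl]-4-oxo-4H-pyran-2-yl}-4-hydroxy-2,3-dimethoxycyclobut-2-en-1-one (racemic), via lithiopyranone 9 (not isolated)
Conditions: lithium 2,2,6,6-tetramethylpiperidide (1.15 equiv, from 2,2,6,6-tetramethylpiperidine and n-BuLi), THF, −78 °C, 15 min; cannulate into 8 (1.3 equiv), THF, −78 °C; AcOH, −78 °C
Reagents that add atoms: none
Why: Deprotonative lithiation of the pyranone by a hindered amide at the C6–H bond α to the ring oxygen (the most acidic site of 4-pyranones and chromones), followed by the standard 1,2-addition of a vinyl-lithium to one carbonyl of a dialkyl squarate, should give the carbinol, whose single stereocentre forms racemic and is destroyed in step 6; lithiation at C5 instead would be harmless, because that adduct would converge on the same hydroquinone in step 6.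

**Step 6**
Reactants: 10 4-{6-[3,5-bis(benzyloxy)-2-methoxyphenyl]-4-oxo-4H-pyran-2-yl}-4-hydroxy-2,3-dimethoxycyclobut-2-en-1-one
Product: 14 2-[3,5-bis(benzyloxy)-2-methoxyphenyl]-5-hydroxy-6,7-dimethoxy-4-oxo-4H-chromen-8-yl trifluoromethanesulfonate, via dienylketene 11 (not isolated), via dienone 12 (not isolated), via hydroquinone 13 (not isolated)
Conditions: degassed toluene, 110 °C, argon; then 0 °C, PhNTf2 (1.05 equiv), Et3N (1.5 equiv), DMAP (0.1 equiv), 0 °C to rt
Reagents that add atoms: N-phenylbis(trifluoromethanesulfonimide), O=S(=O)(N(c1ccccc1)S(=O)(=O)C(F)(F)F)C(F)(F)F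
Why: Thermal conrotatory 4π ring opening of the cyclobutenone, with the hydroxyl rotating outward as donor substituents do, gives the (Z)-dienylketene 11 with the pyranone C5=C6 bond next to the ketene; disrotatory 6π electrocyclisation then joins the ketene carbon to pyranone C5 (the new C4a–C5 bond) to give dienone 12, and enolisation of its C4a–H makes ring A aromatic as hydroquinone 13. The closest known reaction type is the Moore rearrangement of 4-alkenyl- and 4-heteroaryl-4-hydroxycyclobutenones made from squarates to annulated hydroquinones. Ring A is the only ring closed, in a six-atom pericyclic closure onto the only pyranone carbon that is conjugated to the ketene and bears hydrogen (the other neighbour of C6 is the ring oxygen), so there is no regiochemical choice. The one stereocentre formed (C4a of 12) is lost on aromatisation, and no stereocentre remains. The selectivities needed are the outward rotation of the hydroxyl (inward rotation would let it add to the ketene to give a butenolide) and, in the trapping stage, sulfonylation at O8 only: the C5 hydroxyl is tied in a hydrogen bond to the C4 carbonyl and is much less nucleophilic, as in the usual 7-O-selective derivatisation of 5,7-dihydroxyflavones. Trapping in the same flask keeps the air-sensitive hydroquinone from oxidising, and PhNTf2 is chosen because it should not attack the pyranone carbonyl oxygen as triflic anhydride would.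

**Step 7**
Reactants: 14 2-[3,5-bis(benzyloxy)-2-methoxyphenyl]-5-hydroxy-6,7-dimethoxy-4-oxo-4H-chromen-8-yl trifluoromethanesulfonate
Product: 15 2-[3,5-bis(benzyloxy)-2-methoxyphenyl]-5-hydroxy-6,7-dimethoxy-4H-chromen-4-one
Conditions: Pd(OAc)2 (5 mol %), 1,3-bis(diphenylphosphino)propane (6 mol %), HCO2H (3 equiv), Et3N (4.5 equiv), DMF, 70 °C
Reagents that add atoms: none
Why: Palladium-catalysed transfer hydrogenolysis of an aryl triflate (oxidative addition of the C8–O bond to zerovalent palladium formed from Pd(OAc)2, exchange of triflate for formate, loss of CO2 and reductive elimination of the C8–H bond) is established for triflates with two ortho substituents and should leave the benzyl ethers, the chelated phenol and the pyranone untouched.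

**Step 8**
Reactants: 15 2-[3,5-bis(benzyloxy)-2-methoxyphenyl]-5-hydroxy-6,7-dimethoxy-4H-chromen-4-one
Product: 16 2-(3,5-dihydroxy-2-methoxyphenyl)-5-hydroxy-6,7-dimethoxy-4H-chromen-4-one (target)
Conditions: H2 (1 atm), Pd/C (10% Pd on carbon), EtOAc/MeOH, rt
Reagents that add atoms: none
Why: Catalytic hydrogenolysis of the two benzyl aryl ethers over palladium on carbon at one atmosphere is the standard last step of flavone syntheses, since the C2=C3 bond (a vinylogous ester conjugated with both arenes) and the methyl ethers should not be attacked if the reaction is stopped after uptake of two equivalents of hydrogen.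

**Compound list**
1 | 3,5-bis(benzyloxy)benzoic acid | OC(=O)c1cc(OCc2ccccc2)cc(OCc2ccccc2)c1 | starting material
2 | 3,5-bis(benzyloxy)-2-bromobenzoic acid | OC(=O)c1cc(OCc2ccccc2)cc(OCc2ccccc2)c1Br | intermediate
3 | 3,5-bis(benzyloxy)-2-methoxybenzoic acid | COc1c(OCc2ccccc2)cc(OCc2ccccc2)cc1C(O)=O | intermediate
4 | (E)-4-methoxybut-3-en-2-one | CO/C=C/C(C)=O | starting material
5 | 3,5-bis(benzyloxy)-2-methoxybenzoyl chloride | COc1c(OCc2ccccc2)cc(OCc2ccccc2)cc1C(Cl)=O | intermediate (not isolated)
6 | (E)-1-[3,5-bis(benzyloxy)-2-methoxyphenyl]-5-methoxypent-4-ene-1,3-dione | COc1c(OCc2ccccc2)cc(OCc2ccccc2)cc1C(=O)CC(=O)/C=C/OC | intermediate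
7 | 2-[3,5-bis(benzyloxy)-2-methoxyphenyl]-4H-pyran-4-one | COc1c(OCc2ccccc2)cc(OCc2ccccc2)cc1-c1cc(=O)cco1 | intermediate
8 | dimethyl squarate (3,4-dimethoxycyclobut-3-ene-1,2-dione) | COC1=C(OC)C(=O)C1=O | starting material
9 | {6-[3,5-bis(benzyloxy)-2-methoxyphenyl]-4-oxo-4H-pyran-2-yl}lithium | COc1c(OCc2ccccc2)cc(OCc2ccccc2)cc1-c1cc(=O)cc([Li])o1 | intermediate (not isolated)
10 | 4-{6-[3,5-bis(benzyloxy)-2-methoxyphenyl]-4-oxo-4H-pyran-2-yl}-4-hydroxy-2,3-dimethoxycyclobut-2-en-1-one (racemic) | COC1=C(OC)C(O)(c2cc(=O)cc(-c3cc(OCc4ccccc4)cc(OCc4ccccc4)c3OC)o2)C1=O | intermediate (key-step precursor)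
11 | (3Z)-4-{6-[3,5-bis(benzyloxy)-2-methoxyphenyl]-4-oxo-4H-pyran-2-yl}-4-hydroxy-2,3-dimethoxybuta-1,3-dien-1-one | O=C=C(OC)/C(OC)=C(/O)c1cc(=O)cc(-c2cc(OCc3ccccc3)cc(OCc3ccccc3)c2OC)o1 | intermediate (not isolated)
12 | 2-[3,5-bis(benzyloxy)-2-methoxyphenyl]-8-hydroxy-6,7-dimethoxy-4aH-chromene-4,5-dione (racemic) | COC1=C(OC)C(O)=C2OC(c3cc(OCc4ccccc4)cc(OCc4ccccc4)c3OC)=CC(=O)C2C1=O | intermediate (not isolated)
13 | 2-[3,5-bis(benzyloxy)-2-methoxyphenyl]-5,8-dihydroxy-6,7-dimethoxy-4H-chromen-4-one | COc1c(O)c2oc(-c3cc(OCc4ccccc4)cc(OCc4ccccc4)c3OC)cc(=O)c2c(O)c1OC | intermediate (not isolated)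
14 | 2-[3,5-bis(benzyloxy)-2-methoxyphenyl]-5-hydroxy-6,7-dimethoxy-4-oxo-4H-chromen-8-yl trifluoromethanesulfonate | COc1c(OS(=O)(=O)C(F)(F)F)c2oc(-c3cc(OCc4ccccc4)cc(OCc4ccccc4)c3OC)cc(=O)c2c(O)c1OC | intermediate (key-step product)
15 | 2-[3,5-bis(benzyloxy)-2-methoxyphenyl]-5-hydroxy-6,7-dimethoxy-4H-chromen-4-one | COc1cc2oc(-c3cc(OCc4ccccc4)cc(OCc4ccccc4)c3OC)cc(=O)c2c(O)c1OC | intermediate
16 | 2-(3,5-dihydroxy-2-methoxyphenyl)-5-hydroxy-6,7-dimethoxy-4H-chromen-4-one | COc1cc2oc(-c3cc(O)cc(O)c3OC)cc(=O)c2c(O)c1OC | target

**Summary**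
Total step count: 8. Longest linear sequence: 8 steps (1 to 16).

**Steps most likely to fail**

Step 5. The hindered amide may remove the wrong proton (C3 next to the aryl group, a benzylic or a ring B hydrogen), or the lithiated pyranone may add to unreacted pyranone before it meets the squarate. The fallback sets out from 7: zincation at C6 with (tmp)ZnCl·LiCl (tmp = 2,2,6,6-tetramethylpiperidide; THF, rt) and quenching with I2 should give 2-[3,5-bis(benzyloxy)-2-methoxyphenyl]-6-iodo-4H-pyran-4-one F1. Iodine–magnesium exchange (iPrMgCl·LiCl, THF, −40 °C) and addition of the resulting Grignard reagent to 8 at −78 °C would come back to the route at 10.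

Step 6. On ring opening the hydroxyl may rotate inward and capture the ketene as a butenolide, or the hydroquinone may oxidise before it is trapped. The fallback sets out from 10: silylation (Me3SiCl, Et3N, DMAP, CH2Cl2) should give 4-{6-[3,5-bis(benzyloxy)-2-methoxyphenyl]-4-oxo-4H-pyran-2-yl}-2,3-dimethoxy-4-(trimethylsilyloxy)cyclobut-2-en-1-one F2, which has no free hydroxyl to intercept the ketene. Thermolysis in toluene at 110 °C should then give the air-stable monosilyl hydroquinone 2-[3,5-bis(benzyloxy)-2-methoxyphenyl]-5-hydroxy-6,7-dimethoxy-8-(trimethylsilyloxy)-4H-chromen-4-one F3. Desilylation (KF, MeOH, argon) would come back to the route at 13, which is triflated as in the second stage of step 6.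

Step 2. Reduction of the C–Br bond may outrun the slow substitution at a carbon flanked on both sides. The fallback sets out from 2: bromine–lithium exchange on the lithium carboxylate (n-BuLi, 2.2 equiv, THF, −90 °C), trapping with B(OMe)3 and oxidation (H2O2, NaOH) should give 3,5-bis(benzyloxy)-2-hydroxybenzoic acid F4. Double methylation (MeI, K2CO3, DMF) should give methyl 3,5-bis(benzyloxy)-2-methoxybenzoate F5, and saponification (LiOH, THF/H2O) would come back to the route at 3.

**Further compounds**
F1 | step 5 | 2-[3,5-bis(benzyloxy)-2-methoxyphenyl]-6-iodo-4H-pyran-4-one | COc1c(OCc2ccccc2)cc(OCc2ccccc2)cc1-c1cc(=O)cc(I)o1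
F2 | step 6 | 4-{6-[3,5-bis(benzyloxy)-2-methoxyphenyl]-4-oxo-4H-pyran-2-yl}-2,3-dimethoxy-4-(trimethylsilyloxy)cyclobut-2-en-1-one | COC1=C(OC)C(O[Si](C)(C)C)(c2cc(=O)cc(-c3cc(OCc4ccccc4)cc(OCc4ccccc4)c3OC)o2)C1=O
F3 | step 6 | 2-[3,5-bis(benzyloxy)-2-methoxyphenyl]-5-hydroxy-6,7-dimethoxy-8-(trimethylsilyloxy)-4H-chromen-4-one | COc1c(O[Si](C)(C)C)c2oc(-c3cc(OCc4ccccc4)cc(OCc4ccccc4)c3OC)cc(=O)c2c(O)c1OC
F4 | step 2 | 3,5-bis(benzyloxy)-2-hydroxybenzoic acid | OC(=O)c1cc(OCc2ccccc2)cc(OCc2ccccc2)c1O
F5 | step 2 | methyl 3,5-bis(benzyloxy)-2-methoxybenzoate | COC(=O)c1cc(OCc2ccccc2)cc(OCc2ccccc2)c1OC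
A1 | direct plan | 2'-hydroxy-4',5',6'-trimethoxyacetophenone | CC(=O)c1c(O)cc(OC)c(OC)c1OC
A2 | direct plan | 5,6,7-trimethoxy-4-oxochromene-2-carbaldehyde | O=Cc1cc(=O)c2c(OC)c(OC)c(OC)cc2o1
A3 | direct plan | (Z)-3-methoxy-4-(5,6,7-trimethoxy-4-oxochromen-2-yl)but-3-en-2-one | CC(=O)/C(OC)=C/c1cc(=O)c2c(OC)c(OC)c(OC)cc2o1
A4 | direct plan | 4-methoxy-5-(5,6,7-trimethoxy-4-oxochromen-2-yl)cyclohexane-1,3-dione | COC1C(=O)CC(=O)CC1c1cc(=O)c2c(OC)c(OC)c(OC)cc2o1
A5 | direct plan | 2-(3,5-dihydroxy-2-methoxyphenyl)-5,6,7-trimethoxychromen-4-one | COc1cc2oc(-c3cc(O)cc(O)c3OC)cc(=O)c2c(OC)c1OC
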